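**Plan**
- The last bond cut lies in ring C, between the tertiary carbinol carbon shared by rings B and C and the ring C CH2 attached to the C/D-fusion CH of ring D. This CH2 is not bonded to the quaternary carbon, so it can be a primary iodide that closes onto a ring B ketone (iodo enone 35).
- The second cut removes the CH2 bridge between the α'-carbon of the ring B enone and the quaternary carbon of ring D (aldol, dehydration, conjugate reduction), giving AB enone 11 and ring D aldehyde 27.
- Rings A and B arise together by a rhodium-catalysed [4+2+2] cycloaddition of enyne 6 (from (R)-β-citronellene) with butadiene, followed by oxidation of the doubly allylic CH2 and conjugate addition of methyl.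
- Ring D comes from (S)-limonene by ring contraction (ozonolysis, aldol condensation); a Still–Wittig rearrangement builds the quaternary centre and a hydroboration the CH2O arm. The fragments are joined in step 17 and ring C closes last.
- Stereochemistry: ring A methyl from citronellene; ring-fusion CH from substrate control in the cycloaddition; ring B methyl from a chiral copper catalyst; the three ring D centres relayed from the limonene stereocentre; the α'-centre from protonation and equilibration; the carbinol from the chair transition state of the ring closure.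

Key step: step 22

Locants used below: C1–C11 are the bicyclo[6.3.0]undecane locants of the ring A/B part (C1=C2 alkene, C3 carbonyl, C4 α'-carbon, C5 CHMe of ring B, C8 ring-fusion CH, C9 CHMe of ring A). C1'–C3' are those of the ring D cyclopentane (C1' quaternary, C2' bearing the CH2X arm, C3' bearing isopropyl). The (S,R,R)-phosphoramidite ligand of step 6 is O,O'-[(S)-1,1'-binaphthyl-2,2'-diyl] N,N-bis[(R)-1-phenylethyl]phosphoramidite.

Assumption: the copper catalyst of step 6 shows on dienone 9 the same sense of induction as on simple cycloalkenones (S configuration at the new β-centre), the remote C8 centre exerting little bias of its own.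

Step 1
Reactants: 1 (R)-β-citronellene [(3R)-3,7-dimethylocta-1,6-diene]
Product: 3 (4R)-4-methylhex-5-enal, via ozonide 2 (not isolated)
Conditions: O3 (1.0 equiv), CH2Cl2, −78 °C; then Me2S, −78 °C to rt
Reagents that add atoms: ozone, [O-][O+]=O
Why: Ozonolysis with reductive work-up; the electron-rich trisubstituted alkene takes up ozone far faster than the vinyl group, so one equivalent should cut only the isopropylidene end and leave the stereocentre untouched.

Step 2
Reactants: 3 (4R)-4-methylhex-5-enal
Product: 4 (5R)-1,1-dibromo-5-methylhepta-1,6-diene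
Conditions: CBr4, PPh3, CH2Cl2, 0 °C
Reagents that add atoms: carbon tetrabromide, BrC(Br)(Br)Br
Why: Corey–Fuchs dibromo-olefination, a Wittig reaction of the ylide made in the flask from CBr4 and PPh3, which homologates the aldehyde without touching the vinyl group or the stereocentre.

Step 3
Reactants: 4 (5R)-1,1-dibromo-5-methylhepta-1,6-diene
Product: 6 (3R)-3-methyloct-1-en-6-yne, via lithium acetylide 5 (not isolated)
Conditions: n-BuLi (2.1 equiv), THF, −78 to 0 °C; then MeI, 0 °C to rt
Reagents that add atoms: iodomethane, CI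
Why: Second stage of the Corey–Fuchs alkyne synthesis: bromine–lithium exchange, a Fritsch–Buttenberg–Wiechell 1,2-shift and deprotonation give acetylide 5, which is methylated on carbon by iodomethane.

Step 4
Reactants: 6 (3R)-3-methyloct-1-en-6-yne; 7 buta-1,3-diene
Product: 8 (1Z,4Z,8S,9R)-2,9-dimethylbicyclo[6.3.0]undeca-1,4-diene
Conditions: 7 (excess), RhCl(IMes)(cod) (cat.; IMes = 1,3-dimesitylimidazol-2-ylidene), AgOTf (AgOSO2CF3, cat.), toluene, 110 °C, sealed tube
Reagents that add atoms: none
Why: Rhodium-catalysed [4+2+2] cycloaddition of a 1,6-enyne with a 1,3-diene: oxidative cyclisation closes ring A as a rhodacyclopentene, butadiene inserts and reductive elimination closes ring B; the allylic methyl group sits exo in the metallacycle, so the ring-fusion hydrogen at C8 should come out cis to it.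

Step 5
Reactants: 8 (1Z,4Z,8S,9R)-2,9-dimethylbicyclo[6.3.0]undeca-1,4-diene
Product: 9 (1Z,4Z,8S,9R)-2,9-dimethylbicyclo[6.3.0]undeca-1,4-dien-3-one
Conditions: CrO3, 3,5-dimethylpyrazole, CH2Cl2, −20 °C
Reagents that add atoms: chromium trioxide, O=[Cr](=O)=O
Why: Allylic oxidation by the hexavalent chromium complex CrO3·3,5-dimethylpyrazole; the C3 methylene is the only doubly allylic position, has the weakest C–H bonds and should be oxidised to the cross-conjugated dienone ahead of the singly allylic sites.

Step 6
Reactants: 9 (1Z,4Z,8S,9R)-2,9-dimethylbicyclo[6.3.0]undeca-1,4-dien-3-one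
Product: 11 (1Z,5S,8S,9R)-2,5,9-trimethylbicyclo[6.3.0]undec-1-en-3-one, via methylzinc enolate 10 (not isolated)
Conditions: Me2Zn, Cu(OTf)2 (Cu(OSO2CF3)2, cat.), (S,R,R)-phosphoramidite ligand (cat.), toluene, −30 °C; aqueous work-up
Reagents that add atoms: dimethylzinc, C[Zn]C
Why: Copper-catalysed asymmetric conjugate addition of Me2Zn; only the disubstituted enone offers an open β-carbon (C5), the tetrasubstituted enone is inert, and the chiral phosphoramidite–copper catalyst should deliver methyl to the face that makes C5 S before zinc enolate 10 is hydrolysed.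

Step 7
Reactants: 12 (S)-limonene [(4S)-1-methyl-4-(prop-1-en-2-yl)cyclohex-1-ene]
Product: 13 (4S)-1-methyl-4-(propan-2-yl)cyclohex-1-ene
Conditions: H2 (1 atm, stopped after 1 equiv), PtO2 (cat.), EtOH, rt
Reagents that add atoms: none
Why: Chemoselective catalytic hydrogenation; the 1,1-disubstituted isopropenyl alkene is reduced well before the trisubstituted ring alkene, and the stereocentre is not involved.

Step 8
Reactants: 13 (4S)-1-methyl-4-(propan-2-yl)cyclohex-1-ene
Product: 15 (3S)-6-oxo-3-(propan-2-yl)heptanal, via ozonide 14 (not isolated)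
Conditions: O3, CH2Cl2, −78 °C; then Me2S, −78 °C to rt
Reagents that add atoms: ozone, [O-][O+]=O
Why: Ozonolysis of the ring alkene with reductive work-up opens the six-membered ring to the keto aldehyde without affecting the stereocentre.

Step 9
Reactants: 15 (3S)-6-oxo-3-(propan-2-yl)heptanal
Product: 16 (5R)-2-methyl-5-(propan-2-yl)cyclopent-1-ene-1-carbaldehyde
Conditions: piperidine (cat.), AcOH (cat.), benzene, reflux, water removed
Reagents that add atoms: none
Why: Amine-catalysed intramolecular aldol condensation; the enamine of the aldehyde attacks the methyl ketone to close the five-membered ring and dehydration gives the conjugated enal, the established outcome for 6-oxoheptanals of this kind.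

Step 10
Reactants: 16 (5R)-2-methyl-5-(propan-2-yl)cyclopent-1-ene-1-carbaldehyde
Product: 17 [(5R)-2-methyl-5-(propan-2-yl)cyclopent-1-en-1-yl]methanol
Conditions: NaBH4, CeCl3·7H2O, MeOH, 0 °C
Reagents that add atoms: none
Why: Luche reduction, which reduces the enal at the carbonyl group only and leaves the tetrasubstituted alkene in place.

Step 11
Reactants: 17 [(5R)-2-methyl-5-(propan-2-yl)cyclopent-1-en-1-yl]methanol
Product: 19 tributyl({[(5R)-2-methyl-5-(propan-2-yl)cyclopent-1-en-1-yl]methoxy}methyl)stannane, via potassium alkoxide 18 (not isolated)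
Conditions: KH, THF, 0 °C; then Bu3SnCH2I, 0 °C to rt
Reagents that add atoms: tributyl(iodomethyl)stannane, CCCC[Sn](CCCC)(CCCC)CI
Why: Williamson ether synthesis with the reactive iodomethylstannane, the usual entry to the substrate of a Still–Wittig rearrangement.

Step 12
Reactants: 19 tributyl({[(5R)-2-methyl-5-(propan-2-yl)cyclopent-1-en-1-yl]methoxy}methyl)stannane
Product: 22 [(1S,3R)-1-methyl-2-methylidene-3-(propan-2-yl)cyclopentyl]methyl 2,2-dimethylpropanoate, via lithiomethyl ether 20 (not isolated), via lithium alkoxide 21 (not isolated)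
Conditions: n-BuLi, THF, −78 to 0 °C; then t-BuCOCl, −78 °C to rt
Reagents that add atoms: pivaloyl chloride, CC(C)(C)C(=O)Cl
Why: Still–Wittig [2,3]-sigmatropic rearrangement: tin–lithium exchange gives the α-alkoxy organolithium 20, whose carbanion bonds suprafacially to the methyl-bearing alkene carbon on the ring face anti to the neighbouring isopropyl group, which creates the quaternary centre (CH2O trans to isopropyl) and the exocyclic methylene, and alkoxide 21 is acylated in the same flask.

Step 13
Reactants: 22 [(1S,3R)-1-methyl-2-methylidene-3-(propan-2-yl)cyclopentyl]methyl 2,2-dimethylpropanoate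
Product: 24 [(1S,2S,3R)-2-(hydroxymethyl)-1-methyl-3-(propan-2-yl)cyclopentyl]methyl 2,2-dimethylpropanoate, via B-alkyl-9-BBN 23 (not isolated)
Conditions: 9-BBN, THF, 65 °C; then H2O2, aq. NaOH, 0 °C to rt
Reagents that add atoms: hydrogen peroxide, OO
Why: Hydroboration–oxidation, anti-Markovnikov at the exocyclic methylene; 9-BBN should approach the face opposite to both the isopropyl group and the ring methyl, so that hydrogen enters C2' on the CH2OPiv face and the new CH2OH ends up cis to isopropyl and methyl.

Step 14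
Reactants: 24 [(1S,2S,3R)-2-(hydroxymethyl)-1-methyl-3-(propan-2-yl)cyclopentyl]methyl 2,2-dimethylpropanoate
Product: 25 [(1S,2S,3R)-2-({[tert-butyl(dimethyl)silyl]oxy}methyl)-1-methyl-3-(propan-2-yl)cyclopentyl]methyl 2,2-dimethylpropanoate
Conditions: TBSCl, imidazole, DMF, rt
Reagents that add atoms: tert-butyl(chloro)dimethylsilane, CC(C)(C)[Si](C)(C)Cl
Why: Standard silylation of a primary alcohol, chosen because the silyl ether survives the reductive, basic and oxidative steps up to step 19.

Step 15
Reactants: 25 [(1S,2S,3R)-2-({[tert-butyl(dimethyl)silyl]oxy}methyl)-1-methyl-3-(propan-2-yl)cyclopentyl]methyl 2,2-dimethylpropanoate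
Product: 26 [(1S,2S,3R)-2-({[tert-butyl(dimethyl)silyl]oxy}methyl)-1-methyl-3-(propan-2-yl)cyclopentyl]methanol
Conditions: i-Bu2AlH, CH2Cl2, −78 °C
Reagents that add atoms: none
Why: Reductive cleavage of the pivalate ester by the aluminium hydride, to which the silyl ether is inert.

Step 16
Reactants: 26 [(1S,2S,3R)-2-({[tert-butyl(dimethyl)silyl]oxy}methyl)-1-methyl-3-(propan-2-yl)cyclopentyl]methanol
Product: 27 (1S,2S,3R)-2-({[tert-butyl(dimethyl)silyl]oxy}methyl)-1-methyl-3-(propan-2-yl)cyclopentane-1-carbaldehyde
Conditions: Dess–Martin periodinane, CH2Cl2, rt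
Reagents that add atoms: none
Why: Dess–Martin oxidation of the neopentyl-type primary alcohol to the aldehyde, which has no α-hydrogen and cannot epimerise.

Step 17
Reactants: 11 (1Z,5S,8S,9R)-2,5,9-trimethylbicyclo[6.3.0]undec-1-en-3-one; 27 (1S,2S,3R)-2-({[tert-butyl(dimethyl)silyl]oxy}methyl)-1-methyl-3-(propan-2-yl)cyclopentane-1-carbaldehyde
Product: 29 (1Z,4S,5S,8S,9R)-4-{[(1S,2S,3R)-2-({[tert-butyl(dimethyl)silyl]oxy}methyl)-1-methyl-3-(propan-2-yl)cyclopentyl](hydroxy)methyl}-2,5,9-trimethylbicyclo[6.3.0]undec-1-en-3-one (both carbinol epimers), via lithium enolate 28 (not isolated)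
Conditions: LiN(i-Pr)2, THF, −78 °C; then 27, −78 °C; aqueous quench at −78 °C
Reagents that add atoms: none
Why: Directed aldol addition: LiN(i-Pr)2 removes a proton kinetically from the α'-CH2 (C4) of the enone, and the cross-conjugated enolate 28 adds to the non-enolisable aldehyde on its peripheral face anti to the C5 methyl, the carbinol centre being formed as a mixture that is removed in step 18.

Step 18
Reactants: 29 aldol adduct (both carbinol epimers)
Product: 31 (1Z,4E,5S,8S,9R)-4-{[(1R,2S,3R)-2-({[tert-butyl(dimethyl)silyl]oxy}methyl)-1-methyl-3-(propan-2-yl)cyclopentyl]methylidene}-2,5,9-trimethylbicyclo[6.3.0]undec-1-en-3-one, via mesylate 30 (not isolated)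
Conditions: MsCl, Et3N, CH2Cl2, 0 °C; then DBU, rt
Reagents that add atoms: none
Why: Mesylation followed by E1cB elimination of the β-mesyloxy ketone gives the conjugated exocyclic enone, expected as the E isomer with the bulky ring D unit turned away from the carbonyl group.

Step 19
Reactants: 31 exocyclic enone
Product: 33 (1Z,4R,5S,8S,9R)-4-{[(1R,2S,3R)-2-({[tert-butyl(dimethyl)silyl]oxy}methyl)-1-methyl-3-(propan-2-yl)cyclopentyl]methyl}-2,5,9-trimethylbicyclo[6.3.0]undec-1-en-3-one, via copper enolate 32 (not isolated)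
Conditions: [(Ph3P)CuH]6, benzene, H2O (2 equiv), rt; then DBU (cat.), CH2Cl2, rt
Reagents that add atoms: none
Why: Copper hydride conjugate reduction: hydride adds to the monosubstituted β-carbon of the exocyclic enone while the tetrasubstituted enone is inert, copper enolate 32 should be protonated on its exposed peripheral face (syn to the out-of-plane C5 methyl), and DBU then equilibrates C4 towards the trans-4,5-disubstituted ketone, expected to be the more stable epimer.

Step 20
Reactants: 33 silyl ether ketone
Product: 34 (1Z,4R,5S,8S,9R)-4-{[(1R,2S,3R)-2-(hydroxymethyl)-1-methyl-3-(propan-2-yl)cyclopentyl]methyl}-2,5,9-trimethylbicyclo[6.3.0]undec-1-en-3-one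
Conditions: HF·pyridine, THF, 0 °C to rt
Reagents that add atoms: none
Why: Fluoride-induced cleavage of the silyl ether under mildly acidic conditions that do not enolise the ketone.

Step 21
Reactants: 34 hydroxy enone
Product: 35 (1Z,4R,5S,8S,9R)-4-{[(1R,2S,3R)-2-(iodomethyl)-1-methyl-3-(propan-2-yl)cyclopentyl]methyl}-2,5,9-trimethylbicyclo[6.3.0]undec-1-en-3-one
Conditions: I2, PPh3, imidazole, CH2Cl2, 0 °C to rt
Reagents that add atoms: iodine, II
Why: Appel iodination; the oxyphosphonium of the primary alcohol is displaced by iodide at the CH2 group, so no stereocentre is touched.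

Step 22
Reactants: 35 iodo enone
Product: 37 target, via alkylsamarium 36 (not isolated)
Conditions: SmI2 (2.5 equiv), NiI2 (cat.), THF, 0 °C, high dilution; aqueous work-up
Reagents that add atoms: none
Why: Barbier cyclisation: two single-electron transfers from divalent samarium (mediated by catalytic NiI2) turn the primary C–I bond of 35 into alkylsamarium 36, which adds to the carbonyl carbon C3 of ring B; the closest known reaction type is the SmI2-promoted cyclisation of ω-iodo ketones to tertiary cycloalkanols. Ring C closes in a 6-exo-trig mode, the new bond running from the CH2 on the C/D-fusion carbon to the former carbonyl carbon, so the quaternary carbon is not involved. The one new stereocentre, the carbinol carbon, is controlled by the adjacent C4 centre: with the C4–H bond eclipsing the C3–C2 bond to avoid the fully substituted C2, the tether lies on the oxygen side and reaches the carbonyl carbon through a chair in which both ring B bonds and both ring D bonds are equatorial, which places the oxygen axial, anti to H-4 and on the face opposite the angular methyl (trans B/C fusion). The step needs reduction of the iodide to outpace reduction of the enone, and 1,2- rather than 1,4-addition. Leaving out HMPA and any proton source keeps ketyl formation slow and reversible, the β-carbon of the enone is tetrasubstituted and could only be reached through an eight-membered ring, and alkylsamarium reagents are hard nucleophiles. Aqueous work-up of the samarium alkoxide gives 37 directly.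

**Compound list**
1 | (R)-β-citronellene, (3R)-3,7-dimethylocta-1,6-diene | CC(C)=CCC[C@@H](C)C=C | starting material
2 | ozonide, 3,3-dimethyl-5-[(3R)-3-methylpent-4-en-1-yl]-1,2,4-trioxolane | CC1(C)OOC(CC[C@@H](C)C=C)O1 | intermediate
3 | (4R)-4-methylhex-5-enal | O=CCC[C@@H](C)C=C | intermediate
4 | (5R)-1,1-dibromo-5-methylhepta-1,6-diene | BrC(Br)=CCC[C@@H](C)C=C | intermediate
5 | lithium acetylide, [(5R)-5-methylhept-6-en-1-yn-1-yl]lithium | [Li]C#CCC[C@@H](C)C=C | intermediate
6 | (3R)-3-methyloct-1-en-6-yne | CC#CCC[C@@H](C)C=C | intermediate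
7 | buta-1,3-diene | C=CC=C | starting material
8 | (1Z,4Z,8S,9R)-2,9-dimethylbicyclo[6.3.0]undeca-1,4-diene | C/C1=C2\CC[C@@H](C)[C@@H]2CC/C=C\C1 | intermediate
9 | (1Z,4Z,8S,9R)-2,9-dimethylbicyclo[6.3.0]undeca-1,4-dien-3-one | C/C1=C2\CC[C@@H](C)[C@@H]2CC/C=C\C1=O | intermediate
10 | methylzinc enolate of 11 (C3–O–ZnMe, C3=C4) | C/C1=C2\CC[C@@H](C)[C@@H]2CC[C@H](C)C=C1O[Zn]C | intermediate
11 | AB enone, (1Z,5S,8S,9R)-2,5,9-trimethylbicyclo[6.3.0]undec-1-en-3-one | C/C1=C2\CC[C@@H](C)[C@@H]2CC[C@H](C)CC1=O | intermediate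
12 | (S)-limonene, (4S)-1-methyl-4-(prop-1-en-2-yl)cyclohex-1-ene | CC1=CC[C@H](CC1)C(C)=C | starting material
13 | (4S)-1-methyl-4-(propan-2-yl)cyclohex-1-ene | CC1=CC[C@H](CC1)C(C)C | intermediate
14 | ozonide, (4S)-1-methyl-4-(propan-2-yl)-7,8,9-trioxabicyclo[4.2.1]nonane | CC12CC[C@H](C(C)C)CC(OO1)O2 | intermediate
15 | (3S)-6-oxo-3-(propan-2-yl)heptanal | O=CC[C@H](CCC(C)=O)C(C)C | intermediate
16 | (5R)-2-methyl-5-(propan-2-yl)cyclopent-1-ene-1-carbaldehyde | O=CC1=C(C)CC[C@@H]1C(C)C | intermediate
17 | [(5R)-2-methyl-5-(propan-2-yl)cyclopent-1-en-1-yl]methanol | OCC1=C(C)CC[C@@H]1C(C)C | intermediate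
18 | potassium alkoxide of 17 | [K]OCC1=C(C)CC[C@@H]1C(C)C | intermediate
19 | tributyl({[(5R)-2-methyl-5-(propan-2-yl)cyclopent-1-en-1-yl]methoxy}methyl)stannane | CCCC[Sn](CCCC)(CCCC)COCC1=C(C)CC[C@@H]1C(C)C | intermediate
20 | lithiomethyl ether, ({[(5R)-2-methyl-5-(propan-2-yl)cyclopent-1-en-1-yl]methoxy}methyl)lithium | [Li]COCC1=C(C)CC[C@@H]1C(C)C | intermediate
21 | lithium [(1S,3R)-1-methyl-2-methylidene-3-(propan-2-yl)cyclopentyl]methanolate | [Li]OC[C@@]1(C)CC[C@H](C(C)C)C1=C | intermediate
22 | [(1S,3R)-1-methyl-2-methylidene-3-(propan-2-yl)cyclopentyl]methyl 2,2-dimethylpropanoate | CC(C)(C)C(=O)OC[C@@]1(C)CC[C@H](C(C)C)C1=C | intermediate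
23 | B-alkyl-9-BBN, [(1S,2S,3R)-2-(9-borabicyclo[3.3.1]nonan-9-ylmethyl)-1-methyl-3-(propan-2-yl)cyclopentyl]methyl 2,2-dimethylpropanoate | CC(C)(C)C(=O)OC[C@@]1(C)CC[C@H](C(C)C)[C@@H]1CB1C2CCCC1CCC2 | intermediate
24 | [(1S,2S,3R)-2-(hydroxymethyl)-1-methyl-3-(propan-2-yl)cyclopentyl]methyl 2,2-dimethylpropanoate | CC(C)(C)C(=O)OC[C@@]1(C)CC[C@H](C(C)C)[C@@H]1CO | intermediate
25 | [(1S,2S,3R)-2-({[tert-butyl(dimethyl)silyl]oxy}methyl)-1-methyl-3-(propan-2-yl)cyclopentyl]methyl 2,2-dimethylpropanoate | CC(C)(C)C(=O)OC[C@@]1(C)CC[C@H](C(C)C)[C@@H]1CO[Si](C)(C)C(C)(C)C | intermediate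
26 | [(1S,2S,3R)-2-({[tert-butyl(dimethyl)silyl]oxy}methyl)-1-methyl-3-(propan-2-yl)cyclopentyl]methanol | OC[C@@]1(C)CC[C@H](C(C)C)[C@@H]1CO[Si](C)(C)C(C)(C)C | intermediate
27 | ring D aldehyde, (1S,2S,3R)-2-({[tert-butyl(dimethyl)silyl]oxy}methyl)-1-methyl-3-(propan-2-yl)cyclopentane-1-carbaldehyde | O=C[C@@]1(C)CC[C@H](C(C)C)[C@@H]1CO[Si](C)(C)C(C)(C)C | intermediate
28 | lithium enolate of 11 (C3–OLi, C3=C4) | C/C1=C2\CC[C@@H](C)[C@@H]2CC[C@H](C)C=C1O[Li] | intermediate
29 | aldol adduct, 11 carrying at C4 (S) the CH(OH) group bonded to C1' of the ring D unit of 27, both carbinol epimers | C/C1=C2\CC[C@@H](C)[C@@H]2CC[C@H](C)[C@@H](C(O)[C@@]3(C)CC[C@H](C(C)C)[C@@H]3CO[Si](C)(C)C(C)(C)C)C1=O | intermediate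
30 | mesylate of 29 | C/C1=C2\CC[C@@H](C)[C@@H]2CC[C@H](C)[C@@H](C(OS(C)(=O)=O)[C@@]3(C)CC[C@H](C(C)C)[C@@H]3CO[Si](C)(C)C(C)(C)C)C1=O | intermediate
31 | (1Z,4E,5S,8S,9R)-4-{[(1R,2S,3R)-2-({[tert-butyl(dimethyl)silyl]oxy}methyl)-1-methyl-3-(propan-2-yl)cyclopentyl]methylidene}-2,5,9-trimethylbicyclo[6.3.0]undec-1-en-3-one | C/C1=C2\CC[C@@H](C)[C@@H]2CC[C@H](C)/C(=C\[C@@]3(C)CC[C@H](C(C)C)[C@@H]3CO[Si](C)(C)C(C)(C)C)C1=O | intermediate
32 | copper enolate of 33 (C3–OCu, C3=C4) | C/C1=C2\CC[C@@H](C)[C@@H]2CC[C@H](C)C(C[C@@]3(C)CC[C@H](C(C)C)[C@@H]3CO[Si](C)(C)C(C)(C)C)=C1O[Cu] | intermediate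
33 | (1Z,4R,5S,8S,9R)-4-{[(1R,2S,3R)-2-({[tert-butyl(dimethyl)silyl]oxy}methyl)-1-methyl-3-(propan-2-yl)cyclopentyl]methyl}-2,5,9-trimethylbicyclo[6.3.0]undec-1-en-3-one | C/C1=C2\CC[C@@H](C)[C@@H]2CC[C@H](C)[C@@H](C[C@@]3(C)CC[C@H](C(C)C)[C@@H]3CO[Si](C)(C)C(C)(C)C)C1=O | intermediate
34 | (1Z,4R,5S,8S,9R)-4-{[(1R,2S,3R)-2-(hydroxymethyl)-1-methyl-3-(propan-2-yl)cyclopentyl]methyl}-2,5,9-trimethylbicyclo[6.3.0]undec-1-en-3-one | C/C1=C2\CC[C@@H](C)[C@@H]2CC[C@H](C)[C@@H](C[C@@]3(C)CC[C@H](C(C)C)[C@@H]3CO)C1=O | intermediate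
35 | iodo enone, (1Z,4R,5S,8S,9R)-4-{[(1R,2S,3R)-2-(iodomethyl)-1-methyl-3-(propan-2-yl)cyclopentyl]methyl}-2,5,9-trimethylbicyclo[6.3.0]undec-1-en-3-one | C/C1=C2\CC[C@@H](C)[C@@H]2CC[C@H](C)[C@@H](C[C@@]3(C)CC[C@H](C(C)C)[C@@H]3CI)C1=O | intermediate
36 | alkylsamarium, 35 with CH2–SmI2 in place of CH2–I | C/C1=C2\CC[C@@H](C)[C@@H]2CC[C@H](C)[C@@H](C[C@@]3(C)CC[C@H](C(C)C)[C@@H]3C[Sm](I)I)C1=O | intermediate
37 | target | C/C1=C2\CC[C@@H](C)[C@@H]2CC[C@H](C)[C@H]2C[C@@]3(C)CC[C@H](C(C)C)[C@@H]3C[C@]12O | target

**Totals**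
Total step count: 22. Longest linear sequence: 16 steps (steps 7–16, then 17–22); the AB branch (steps 1–6) joins at step 17.

**Steps most likely to fail**

Step 5. The oxidation may proceed with allylic transposition (attack at a terminus of the pentadienyl system, giving conjugated rather than cross-conjugated dienones) or may also oxidise the ring A allylic CH2. The fallback sets out from 8 and uses a Riley oxidation with catalytic SeO2 and t-BuOOH in CH2Cl2, whose ene reaction and [2,3]-shift return oxygen to the carbon that lost hydrogen. This should give (1Z,4Z,8S,9R)-2,9-dimethylbicyclo[6.3.0]undeca-1,4-dien-3-ol F1 as a mixture of carbinol epimers. Oxidation of this doubly allylic alcohol with MnO2 would then give 9, where the route is rejoined.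

Step 19. Protonation of the enolate may occur on the wrong face, and equilibration may not favour the needed C4 epimer, so that the α'-centre is formed with poor or wrong selectivity. The fallback sets out from aldol 29, in which C4 was already fixed during C–C bond formation (electrophile anti to the C5 methyl), and avoids the enone altogether. Thioacylation with 1,1'-thiocarbonyldiimidazole (DMAP, toluene, 80 °C) should give O-{[(1S,2S,3R)-2-({[tert-butyl(dimethyl)silyl]oxy}methyl)-1-methyl-3-(propan-2-yl)cyclopentyl][(1Z,4S,5S,8S,9R)-2,5,9-trimethyl-3-oxobicyclo[6.3.0]undec-1-en-4-yl]methyl} 1H-imidazole-1-carbothioate F2. A Barton–McCombie deoxygenation (Bu3SnH, AIBN, toluene, 90 °C) would then remove the oxygen without touching C4 and return to the route at ketone 33.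

Step 22. Electron transfer to the enone may compete with reduction of the C–I bond (reduction or reductive dimerisation of ring B), or the alkylsamarium may be protonated before it cyclises. The fallback sets out from 35 and replaces the single-electron route by a polar one. Iodine–lithium exchange with t-BuLi (2.2 equiv) in pentane/Et2O at −100 °C is faster than addition of t-BuLi to a carbonyl group and would give the primary alkyllithium, if need be transmetalated with CeCl3 to curb enolisation. This closes the same bond by intramolecular 1,2-addition through the same chair and comes back to the route at 37; no further isolable compound is made.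

**Further compounds**
F1 | step 5 | (1Z,4Z,8S,9R)-2,9-dimethylbicyclo[6.3.0]undeca-1,4-dien-3-ol | C/C1=C2\CC[C@@H](C)[C@@H]2CC/C=C\C1O
F2 | step 19 | O-{[(1S,2S,3R)-2-({[tert-butyl(dimethyl)silyl]oxy}methyl)-1-methyl-3-(propan-2-yl)cyclopentyl][(1Z,4S,5S,8S,9R)-2,5,9-trimethyl-3-oxobicyclo[6.3.0]undec-1-en-4-yl]methyl} 1H-imidazole-1-carbothioate | C/C1=C2\CC[C@@H](C)[C@@H]2CC[C@H](C)[C@@H](C(OC(=S)n3ccnc3)[C@@]4(C)CC[C@H](C(C)C)[C@@H]4CO[Si](C)(C)C(C)(C)C)C1=O
F0 | step 22 | none | none
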